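**Retrosynthetic overview**

1. Numbering used in the text (target): ring B = C1 (CH bearing the side chain), C2 and C3 (CH2), C4 (CH–CH3), fused at C4a/C8a to the arene (C5–OH, C6–OH, C7–CO2H, C8–H); side chain = 7-hydroxy-6-methylheptan-2-yl, C2′ (on C1) to C7′.
2. Key disconnection: ring B is opened at C1–C2 and C3–C4, giving an o-quinodimethane (C1=C8a–C4a=C4) and a two-carbon C2=C3 unit. In the forward sense an o-alkylbenzaldehyde (C4 as CHO, C1 as benzylic CH2) is photoenolized and trapped intramolecularly by a vinyl group tied through sulfur to side-chain C3′ (temporary thiolane); Raney nickel then excises the sulfur, leaving C2, C3 and C3′ as CH2.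
3. Enabling feature: C1 and C4 are benzylic carbons on ortho-related arene carbons (C8a, C4a), so the arene lends its C4a–C8a bond to a diene whose termini are exactly C1 and C4. C4 lies next to the C5 oxygen (hydrogen-bonded E-photoenol), and C1 carries the CH(CH3)–CH2 unit C2′–C3′, so a tether on C3′ lets the C2′ stereocentre set C1 through A(1,3) strain against the peri C8–H.
4. Ring order: the arene is bought; ring B and the temporary thiolane close together in step 12; the thiolane is opened in step 13; the C4 methyl (trans to the side chain) comes from SN1 methylation of the benzylic alcohol left by the photoenol, and the C7 carboxyl from a late ortho-lithiation/CO2 quench.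
5. Building blocks: C6′ from (S)-3-bromo-2-methylpropan-1-ol, C2′/C3′ from an Evans syn aldol, the arene from 6-bromo-2,3-dimethoxybenzaldehyde (Negishi coupling).

Key step: step 12

Remark (assumption): the sulfur-bearing C2 and the C4 carbinol of 20 are temporary centres whose epimers converge in steps 13 and 14, so 20 is drawn as the expected trans-fused isomer; IUPAC names of intermediates may number the ring differently from the target numbering used in the text (TBS = tert-butyldimethylsilyl).

**Route**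

Step 1
Reactants: 1 (S)-3-bromo-2-methylpropan-1-ol
Product: 2 (S)-(3-bromo-2-methylpropoxy)(tert-butyl)dimethylsilane
Conditions: TBSCl, imidazole, CH2Cl2, 0 °C → rt
Reagents that add atoms: tert-butyldimethylsilyl chloride, CC(C)(C)[Si](C)(C)Cl
Why: Standard silylation of a primary alcohol; the stereocentre (future C6′) is not touched.

Step 2
Reactants: 2 (S)-(3-bromo-2-methylpropoxy)(tert-butyl)dimethylsilane
Product: 3 (R)-5-[(tert-butyldimethylsilyl)oxy]-4-methylpentanenitrile
Conditions: MeCN, n-BuLi, THF, −78 °C; then 2, DMPU, −78 → 0 °C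
Reagents that add atoms: acetonitrile, CC#N
Why: SN2 alkylation of lithioacetonitrile by the primary bromide adds C3′ and C4′ as a two-carbon nitrile; the stereocentre is not touched (the descriptor changes only by priority).

Step 3
Reactants: 3 (R)-5-[(tert-butyldimethylsilyl)oxy]-4-methylpentanenitrile
Product: 4 (R)-5-[(tert-butyldimethylsilyl)oxy]-4-methylpentanal
Conditions: i-Bu2AlH, CH2Cl2, −78 °C; aq. Rochelle salt
Reagents that add atoms: water, O
Why: Partial reduction of the nitrile to the N-aluminio imine and hydrolysis on work-up (DIBAL-H nitrile reduction); the stereocentre is γ to the carbonyl and cannot epimerize.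

Step 4
Reactants: 5 (S)-4-benzyl-3-propanoyl-1,3-oxazolidin-2-one; 4 (R)-5-[(tert-butyldimethylsilyl)oxy]-4-methylpentanal
Product: 7 (S)-4-benzyl-3-[(2S,3R,6R)-7-[(tert-butyldimethylsilyl)oxy]-3-hydroxy-2,6-dimethylheptanoyl]-1,3-oxazolidin-2-one, via boron enolate 6 (not isolated)
Conditions: n-Bu2BOTf, i-Pr2NEt, CH2Cl2, 0 °C; then 4, −78 → 0 °C; pH 7 buffer, MeOH, H2O2
Reagents that add atoms: none
Why: Evans syn aldol: the Z-boron enolate reacts through a Zimmerman–Traxler chair in which the (S)-benzyl auxiliary fixes the enolate face, setting the C2′ methyl (2S) and the C3′ hydroxyl (3R) syn.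

Step 5
Reactants: 7 (S)-4-benzyl-3-[(2S,3R,6R)-7-[(tert-butyldimethylsilyl)oxy]-3-hydroxy-2,6-dimethylheptanoyl]-1,3-oxazolidin-2-one
Product: 8 (2R,3R,6R)-7-[(tert-butyldimethylsilyl)oxy]-2,6-dimethylheptane-1,3-diol
Conditions: LiBH4, MeOH (1 equiv), THF, 0 °C
Reagents that add atoms: none
Why: Reductive cleavage of the N-acyl oxazolidinone gives the primary alcohol (future C1) and returns the auxiliary; no stereocentre is touched.

Step 6
Reactants: 8 (2R,3R,6R)-7-[(tert-butyldimethylsilyl)oxy]-2,6-dimethylheptane-1,3-diol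
Product: 9 (2S,3R,6R)-7-[(tert-butyldimethylsilyl)oxy]-1-iodo-2,6-dimethylheptan-3-ol
Conditions: I2, PPh3, imidazole, CH2Cl2, 0 °C
Reagents that add atoms: iodine, II
Why: Garegg–Samuelsson (Appel-type) iodination is selective for the primary hydroxyl over the hindered secondary one; no stereocentre is touched.

Step 7
Reactants: 9 (2S,3R,6R)-7-[(tert-butyldimethylsilyl)oxy]-1-iodo-2,6-dimethylheptan-3-ol
Product: 10 (2S,3R,6R)-7-[(tert-butyldimethylsilyl)oxy]-1-iodo-2,6-dimethylheptan-3-yl acetate
Conditions: Ac2O, pyridine, DMAP (cat.), CH2Cl2, 0 °C → rt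
Reagents that add atoms: acetic anhydride, CC(=O)OC(C)=O
Why: Acetylation masks the secondary hydroxyl so that the alkylzinc reagent of step 8 carries no acidic proton; no stereocentre is touched.

Step 8
Reactants: 10 (2S,3R,6R)-7-[(tert-butyldimethylsilyl)oxy]-1-iodo-2,6-dimethylheptan-3-yl acetate; 11 6-bromo-2,3-dimethoxybenzaldehyde
Product: 13 (2R,3R,6R)-7-[(tert-butyldimethylsilyl)oxy]-1-(2-formyl-3,4-dimethoxyphenyl)-2,6-dimethylheptan-3-yl acetate, via alkylzinc iodide 12 (not isolated)
Conditions: Zn dust, LiCl, THF, 40 °C; then 11, Pd(OAc)2 (2 mol%), SPhos (4 mol%), THF, rt → 45 °C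
Reagents that add atoms: none
Why: Negishi coupling: LiCl-assisted zinc insertion into the primary C–I bond and sp3–sp2 coupling on zerovalent palladium form the C8a–C1 bond and tolerate the aldehyde, the acetate and the silyl ether; no stereocentre is touched.

Step 9
Reactants: 13 (2R,3R,6R)-7-[(tert-butyldimethylsilyl)oxy]-1-(2-formyl-3,4-dimethoxyphenyl)-2,6-dimethylheptan-3-yl acetate
Product: 14 6-[(2R,3R,6R)-7-[(tert-butyldimethylsilyl)oxy]-3-hydroxy-2,6-dimethylheptyl]-2,3-dimethoxybenzaldehyde
Conditions: K2CO3 (cat.), MeOH, rt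
Reagents that add atoms: none
Why: Base-catalysed transesterification frees the secondary alcohol; the aldehyde has no α-hydrogen and no stereocentre is touched.

Step 10
Reactants: 14 6-[(2R,3R,6R)-7-[(tert-butyldimethylsilyl)oxy]-3-hydroxy-2,6-dimethylheptyl]-2,3-dimethoxybenzaldehyde
Product: 16 S-[(2R,3S,6R)-7-[(tert-butyldimethylsilyl)oxy]-1-(2-formyl-3,4-dimethoxyphenyl)-2,6-dimethylheptan-3-yl] ethanethioate, via triflate 15 (not isolated)
Conditions: Tf2O, 2,6-lutidine, CH2Cl2, −40 °C; then KSAc, DMF, −20 °C → rt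
Reagents that add atoms: potassium thioacetate, CC(=O)[S-].[K+]
Why: SN2 displacement of the secondary triflate by thioacetate inverts C3′ (3R → 3S), placing sulfur anti to the C2′ methyl, the arrangement that puts the rest of the chain exo in the later cycloaddition.

Step 11
Reactants: 16 S-[(2R,3S,6R)-7-[(tert-butyldimethylsilyl)oxy]-1-(2-formyl-3,4-dimethoxyphenyl)-2,6-dimethylheptan-3-yl] ethanethioate
Product: 18 6-[(2R,3S,6R)-7-[(tert-butyldimethylsilyl)oxy]-3-(ethenylsulfanyl)-2,6-dimethylheptyl]-2,3-dimethoxybenzaldehyde, via potassium thiolate 17 (not isolated)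
Conditions: K2CO3, MeOH (degassed), 0 °C → rt; evaporate; then vinyl bromide (1 M in THF), Pd2(dba)3 (2.5 mol%), Xantphos (5 mol%), 1,4-dioxane, 60 °C
Reagents that add atoms: bromoethene (vinyl bromide), C=CBr
Why: Methanolysis of the thioester and palladium-catalysed C–S coupling of the thiolate with vinyl bromide (Migita-type) install the S-vinyl dienophile; the C3′–S bond is not broken, so its configuration is kept.

Step 12
Reactants: 18 6-[(2R,3S,6R)-7-[(tert-butyldimethylsilyl)oxy]-3-(ethenylsulfanyl)-2,6-dimethylheptyl]-2,3-dimethoxybenzaldehyde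
Product: 20 (1R,2S,3aS,5S,9bS)-2-[(3R)-4-[(tert-butyldimethylsilyl)oxy]-3-methylbutyl]-6,7-dimethoxy-1-methyl-1,2,3a,4,5,9b-hexahydronaphtho[2,1-b]thiophen-5-ol (thiolane-fused tetralol; trans ring fusion), via photoenol 19 (not isolated)
Conditions: hν (365 nm), degassed toluene (5 mM), 25 °C
Reagents that add atoms: none
Why: Proposed new method: n,π* excitation of the o-alkylbenzaldehyde triggers 1,5-hydrogen transfer from the benzylic CH2 to give the (E)-hydroxy-o-quinodimethane 19 (OH outward and hydrogen-bonded to the neighbouring OMe, side chain outward), which the tethered vinyl sulfide traps thermally in a concerted suprafacial [4+2] that restores aromaticity; the closest known reactions are intramolecular photoenolization/Diels–Alder reactions of o-alkylbenzaldehydes with tethered acceptor alkenes and thermal o-quinodimethane cycloadditions to unactivated tethered alkenes, the vinyl sulfide being new as the dienophile. Ring B closes as the six-membered cycloadduct ring (diene C1=C8a–C4a=C4, dienophile C2=C3), and the thiolane closes as the five-membered tether ring of a type 1 intramolecular Diels–Alder reaction with a three-atom tether (C2′, C3′, S), expected through the exo-tether transition state (trans ring fusion). C1 is set by the C2′ stereocentre: A(1,3) strain with the peri C8–H keeps H-2′ in the diene plane, so the tether carbon C3′ and the C2′ methyl lie on opposite faces and the dienophile reaches only the face that gives the (1S) configuration of the target. The C4 carbinol (OH cis to the side chain, from the E,E-diene geometry) and the sulfur-bearing C2 are temporary and are erased in steps 14 and 13. The step needs facial selectivity on the diene and regiocontrol, both secured by the short sulfur tether together with the C2′/C3′ anti arrangement from steps 4 and 10; reversion of the photoenol to 18 is non-destructive and only recycles the substrate.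

Step 13
Reactants: 20 (1R,2S,3aS,5S,9bS)-2-[(3R)-4-[(tert-butyldimethylsilyl)oxy]-3-methylbutyl]-6,7-dimethoxy-1-methyl-1,2,3a,4,5,9b-hexahydronaphtho[2,1-b]thiophen-5-ol
Product: 21 (1S,4S)-4-[(2S,6R)-7-[(tert-butyldimethylsilyl)oxy]-6-methylheptan-2-yl]-7,8-dimethoxy-1,2,3,4-tetrahydronaphthalen-1-ol
Conditions: Raney Ni (W-2, excess), EtOH/THF, rt
Reagents that add atoms: none
Why: Raney nickel desulfurization cleaves both C–S bonds, turning C2 and C3′ into CH2 and removing the temporary ring with its two temporary stereocentres; it is run at room temperature to spare the benzylic C–O bond, and before C-methylation so that the freed side chain can become pseudoaxial for step 14.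

Step 14
Reactants: 21 (1S,4S)-4-[(2S,6R)-7-[(tert-butyldimethylsilyl)oxy]-6-methylheptan-2-yl]-7,8-dimethoxy-1,2,3,4-tetrahydronaphthalen-1-ol
Product: 22 tert-butyl{[(2R,6S)-6-[(1S,4R)-5,6-dimethoxy-4-methyl-1,2,3,4-tetrahydronaphthalen-1-yl]-2-methylheptyl]oxy}dimethylsilane
Conditions: AlMe3 (5 equiv), CH2Cl2, −40 °C → rt
Reagents that add atoms: trimethylaluminium, C[Al](C)C
Why: SN1 methylation of an electron-rich benzylic alcohol with AlMe3 (ionization of the aluminium alkoxide to the o-methoxy-stabilized benzylic cation, methyl transfer from aluminium): pseudoaxial attack anti to the pseudoaxial C1 side chain should give the 1,4-trans (4R) product, in which both benzylic substituents stay clear of the peri positions.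

Step 15
Reactants: 22 tert-butyl{[(2R,6S)-6-[(1S,4R)-5,6-dimethoxy-4-methyl-1,2,3,4-tetrahydronaphthalen-1-yl]-2-methylheptyl]oxy}dimethylsilane
Product: 24 (5R,8S)-8-[(2S,6R)-7-[(tert-butyldimethylsilyl)oxy]-6-methylheptan-2-yl]-3,4-dimethoxy-5-methyl-5,6,7,8-tetrahydronaphthalene-2-carboxylic acid, via aryllithium 23 (not isolated)
Conditions: n-BuLi, TMEDA, Et2O, 0 °C → rt; CO2 (g), −78 °C → rt; aq. HCl
Reagents that add atoms: carbon dioxide, O=C=O
Why: Directed ortho-metalation: the C6 methoxy group directs lithiation to C7, the only ring position ortho to an oxygen, and the CO2 quench gives the benzoic acid; no stereocentre is touched.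

Step 16
Reactants: 24 (5R,8S)-8-[(2S,6R)-7-[(tert-butyldimethylsilyl)oxy]-6-methylheptan-2-yl]-3,4-dimethoxy-5-methyl-5,6,7,8-tetrahydronaphthalene-2-carboxylic acid
Product: 25 (5R,8S)-3,4-dihydroxy-8-[(2S,6R)-7-hydroxy-6-methylheptan-2-yl]-5-methyl-5,6,7,8-tetrahydronaphthalene-2-carboxylic acid (target)
Conditions: BCl3 (8 equiv), n-Bu4NI (4 equiv), CH2Cl2, −78 → 0 °C; then MeOH/H2O, rt
Reagents that add atoms: none
Why: Lewis acid/iodide cleavage of the two aryl methyl ethers (chelation-assisted next to the carboxyl) and loss of the silyl ether in the same operation and acidic work-up should give the target without touching a stereocentre and without halogenating the primary alcohol.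

**Compound list**

1 | (S)-3-bromo-2-methylpropan-1-ol | BrC[C@@H](C)CO | starting material
2 | (S)-(3-bromo-2-methylpropoxy)(tert-butyl)dimethylsilane | BrC[C@@H](C)CO[Si](C)(C)C(C)(C)C | intermediate
3 | (R)-5-[(tert-butyldimethylsilyl)oxy]-4-methylpentanenitrile | N#CCC[C@@H](C)CO[Si](C)(C)C(C)(C)C | intermediate
4 | (R)-5-[(tert-butyldimethylsilyl)oxy]-4-methylpentanal | O=CCC[C@@H](C)CO[Si](C)(C)C(C)(C)C | intermediate
5 | (S)-4-benzyl-3-propanoyl-1,3-oxazolidin-2-one | CCC(=O)N1C(=O)OC[C@@H]1Cc1ccccc1 | starting material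
6 | (Z)-di-n-butylboron enolate of 5 | CCCCB(CCCC)O/C(=C\C)N1C(=O)OC[C@@H]1Cc1ccccc1 | intermediate (not isolated)
7 | (S)-4-benzyl-3-[(2S,3R,6R)-7-[(tert-butyldimethylsilyl)oxy]-3-hydroxy-2,6-dimethylheptanoyl]-1,3-oxazolidin-2-one | CC(C)(C)[Si](C)(C)OC[C@H](C)CC[C@@H](O)[C@H](C)C(=O)N1C(=O)OC[C@@H]1Cc1ccccc1 | intermediate
8 | (2R,3R,6R)-7-[(tert-butyldimethylsilyl)oxy]-2,6-dimethylheptane-1,3-diol | CC(C)(C)[Si](C)(C)OC[C@H](C)CC[C@@H](O)[C@H](C)CO | intermediate
9 | (2S,3R,6R)-7-[(tert-butyldimethylsilyl)oxy]-1-iodo-2,6-dimethylheptan-3-ol | CC(C)(C)[Si](C)(C)OC[C@H](C)CC[C@@H](O)[C@H](C)CI | intermediate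
10 | (2S,3R,6R)-7-[(tert-butyldimethylsilyl)oxy]-1-iodo-2,6-dimethylheptan-3-yl acetate | CC(C)(C)[Si](C)(C)OC[C@H](C)CC[C@@H](OC(C)=O)[C@H](C)CI | intermediate
11 | 6-bromo-2,3-dimethoxybenzaldehyde | O=Cc1c(OC)c(OC)ccc1Br | starting material
12 | alkylzinc iodide from 10 | CC(C)(C)[Si](C)(C)OC[C@H](C)CC[C@@H](OC(C)=O)[C@H](C)C[Zn]I | intermediate (not isolated)
13 | (2R,3R,6R)-7-[(tert-butyldimethylsilyl)oxy]-1-(2-formyl-3,4-dimethoxyphenyl)-2,6-dimethylheptan-3-yl acetate | CC(C)(C)[Si](C)(C)OC[C@H](C)CC[C@@H](OC(C)=O)[C@H](C)Cc1ccc(OC)c(OC)c1C=O | intermediate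
14 | 6-[(2R,3R,6R)-7-[(tert-butyldimethylsilyl)oxy]-3-hydroxy-2,6-dimethylheptyl]-2,3-dimethoxybenzaldehyde | CC(C)(C)[Si](C)(C)OC[C@H](C)CC[C@@H](O)[C@H](C)Cc1ccc(OC)c(OC)c1C=O | intermediate
15 | secondary triflate of 14 | CC(C)(C)[Si](C)(C)OC[C@H](C)CC[C@@H](OS(=O)(=O)C(F)(F)F)[C@H](C)Cc1ccc(OC)c(OC)c1C=O | intermediate (not isolated)
16 | S-[(2R,3S,6R)-7-[(tert-butyldimethylsilyl)oxy]-1-(2-formyl-3,4-dimethoxyphenyl)-2,6-dimethylheptan-3-yl] ethanethioate | CC(C)(C)[Si](C)(C)OC[C@H](C)CC[C@H](SC(C)=O)[C@H](C)Cc1ccc(OC)c(OC)c1C=O | intermediate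
17 | potassium (2R,3S,6R)-7-[(tert-butyldimethylsilyl)oxy]-1-(2-formyl-3,4-dimethoxyphenyl)-2,6-dimethylheptane-3-thiolate | CC(C)(C)[Si](C)(C)OC[C@H](C)CC[C@H]([S-])[C@H](C)Cc1ccc(OC)c(OC)c1C=O.[K+] | intermediate (not isolated)
18 | 6-[(2R,3S,6R)-7-[(tert-butyldimethylsilyl)oxy]-3-(ethenylsulfanyl)-2,6-dimethylheptyl]-2,3-dimethoxybenzaldehyde | CC(C)(C)[Si](C)(C)OC[C@H](C)CC[C@H](SC=C)[C@H](C)Cc1ccc(OC)c(OC)c1C=O | intermediate
19 | (E,E)-hydroxy-o-quinodimethane (photoenol) of 18, OH and side chain both outward | O/C=C1\C(OC)=C(OC)C=C/C1=C\[C@@H](C)[C@@H](SC=C)CC[C@@H](C)CO[Si](C)(C)C(C)(C)C | intermediate (not isolated)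
20 | (1R,2S,3aS,5S,9bS)-2-[(3R)-4-[(tert-butyldimethylsilyl)oxy]-3-methylbutyl]-6,7-dimethoxy-1-methyl-1,2,3a,4,5,9b-hexahydronaphtho[2,1-b]thiophen-5-ol (trans-fused; OH cis to the thiolane carbon on C9b) | CC(C)(C)[Si](C)(C)OC[C@H](C)CC[C@@H]1S[C@H]2C[C@H](O)c3c(OC)c(OC)ccc3[C@@H]2[C@H]1C | intermediate
21 | (1S,4S)-4-[(2S,6R)-7-[(tert-butyldimethylsilyl)oxy]-6-methylheptan-2-yl]-7,8-dimethoxy-1,2,3,4-tetrahydronaphthalen-1-ol | CC(C)(C)[Si](C)(C)OC[C@H](C)CCC[C@H](C)[C@@H]1CC[C@H](O)c2c(OC)c(OC)ccc21 | intermediate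
22 | tert-butyl{[(2R,6S)-6-[(1S,4R)-5,6-dimethoxy-4-methyl-1,2,3,4-tetrahydronaphthalen-1-yl]-2-methylheptyl]oxy}dimethylsilane | CC(C)(C)[Si](C)(C)OC[C@H](C)CCC[C@H](C)[C@@H]1CC[C@@H](C)c2c(OC)c(OC)ccc21 | intermediate
23 | C7 aryllithium of 22 | CC(C)(C)[Si](C)(C)OC[C@H](C)CCC[C@H](C)[C@@H]1CC[C@@H](C)c2c(OC)c(OC)c([Li])cc21 | intermediate (not isolated)
24 | (5R,8S)-8-[(2S,6R)-7-[(tert-butyldimethylsilyl)oxy]-6-methylheptan-2-yl]-3,4-dimethoxy-5-methyl-5,6,7,8-tetrahydronaphthalene-2-carboxylic acid | CC(C)(C)[Si](C)(C)OC[C@H](C)CCC[C@H](C)[C@@H]1CC[C@@H](C)c2c(OC)c(OC)c(C(=O)O)cc21 | intermediate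
25 | (5R,8S)-3,4-dihydroxy-8-[(2S,6R)-7-hydroxy-6-methylheptan-2-yl]-5-methyl-5,6,7,8-tetrahydronaphthalene-2-carboxylic acid | C[C@@H](CO)CCC[C@H](C)[C@@H]1CC[C@@H](C)c2c1cc(C(=O)O)c(O)c2O | target

**Step count and risks**

Total step count: 16. Longest linear sequence: 16 steps (1 → 25); 5 and 11 are bought and enter in steps 4 and 8.

Most likely to fail, first: step 12 (proposed new method). The excited aldehyde may be quenched by electron transfer from the sulfide or may add to the electron-rich vinyl sulfide in a Paternò–Büchi reaction. The cycloaddition of the unactivated dienophile may also be too slow to outrun reversion of the photoenol, and facial control may erode. The fallback uses known chemistry and sets out from 18. Oxidation with mCPBA (2.1 equiv, NaHCO3, CH2Cl2, 0 °C) would give the vinyl sulfone, 6-[(2R,3S,6R)-7-[(tert-butyldimethylsilyl)oxy]-3-(ethenesulfonyl)-2,6-dimethylheptyl]-2,3-dimethoxybenzaldehyde F1. Its irradiation (365 nm, toluene) is an intramolecular photoenolization/Diels–Alder reaction with an acceptor alkene and should give the sulfolane-fused tetralol, the S,S-dioxide of 20, F2. LiAlH4 (Et2O, reflux), which reduces five-membered cyclic sulfones to sulfides, would then return the route to 20.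

Second: step 14. Attack on the benzylic cation may show poor facial selectivity, or the cation may lose a proton to give the dihydronaphthalene. The fallback sets out from 21. Dess–Martin oxidation would give the tetralone, (S)-4-[(2S,6R)-7-[(tert-butyldimethylsilyl)oxy]-6-methylheptan-2-yl]-7,8-dimethoxy-3,4-dihydronaphthalen-1(2H)-one F3. KHMDS/PhNTf2 (THF, −78 °C) would give its enol triflate F4, and MeMgBr with Fe(acac)3 (cat., THF/NMP) the 4-methyl-1,2-dihydronaphthalene F5. Catalyst-controlled asymmetric hydrogenation (H2, 50 bar, [Ir(cod)(L)]BArF with a chiral phosphino-oxazoline L, the enantiomer that delivers hydrogen to the face cis to the C1 side chain, CH2Cl2) would return the route to 22.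

Third: step 13. The benzylic C–O bond may be hydrogenolysed along with the C–S bonds, or the hindered thiolane may be cleaved only partly. The fallback sets out from 20 and carries the benzylic oxygen through the desulfurization at the ketone level. MnO2 (CH2Cl2) would give the tricyclic aryl ketone, the 5-oxo analogue of 20, F6. Raney nickel deactivated in acetone (acetone/EtOH, rt) would open the thiolane to the tetralone F3 named above. NaBH4 (MeOH, 0 °C) would then return the route to 21, either carbinol epimer serving step 14.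

**Further compounds**

F1 | step 12 | 6-[(2R,3S,6R)-7-[(tert-butyldimethylsilyl)oxy]-3-(ethenesulfonyl)-2,6-dimethylheptyl]-2,3-dimethoxybenzaldehyde | CC(C)(C)[Si](C)(C)OC[C@H](C)CC[C@H](S(=O)(=O)C=C)[C@H](C)Cc1ccc(OC)c(OC)c1C=O
F2 | step 12 | 2-[(3R)-4-[(tert-butyldimethylsilyl)oxy]-3-methylbutyl]-5-hydroxy-6,7-dimethoxy-1-methyl-1,2,3a,4,5,9b-hexahydronaphtho[2,1-b]thiophene 3,3-dioxide (stereochemistry as in 20) | CC(C)(C)[Si](C)(C)OC[C@H](C)CC[C@@H]1S(=O)(=O)[C@H]2C[C@H](O)c3c(OC)c(OC)ccc3[C@@H]2[C@H]1C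
F3 | step 14 | (S)-4-[(2S,6R)-7-[(tert-butyldimethylsilyl)oxy]-6-methylheptan-2-yl]-7,8-dimethoxy-3,4-dihydronaphthalen-1(2H)-one | CC(C)(C)[Si](C)(C)OC[C@H](C)CCC[C@H](C)[C@@H]1CCC(=O)c2c(OC)c(OC)ccc21
F4 | step 14 | (S)-4-[(2S,6R)-7-[(tert-butyldimethylsilyl)oxy]-6-methylheptan-2-yl]-7,8-dimethoxy-3,4-dihydronaphthalen-1-yl trifluoromethanesulfonate | CC(C)(C)[Si](C)(C)OC[C@H](C)CCC[C@H](C)[C@@H]1CC=C(OS(=O)(=O)C(F)(F)F)c2c(OC)c(OC)ccc21
F5 | step 14 | tert-butyl{[(2R,6S)-6-[(1S)-5,6-dimethoxy-4-methyl-1,2-dihydronaphthalen-1-yl]-2-methylheptyl]oxy}dimethylsilane | CC(C)(C)[Si](C)(C)OC[C@H](C)CCC[C@H](C)[C@@H]1CC=C(C)c2c(OC)c(OC)ccc21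
F6 | step 13 | 2-[(3R)-4-[(tert-butyldimethylsilyl)oxy]-3-methylbutyl]-6,7-dimethoxy-1-methyl-2,3a,4,9b-tetrahydronaphtho[2,1-b]thiophen-5(1H)-one (stereochemistry as in 20) | CC(C)(C)[Si](C)(C)OC[C@H](C)CC[C@@H]1S[C@H]2CC(=O)c3c(OC)c(OC)ccc3[C@@H]2[C@H]1C
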